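The data were computed for substances that don't exist; scatter was added.

A small charge of free catalyst, 0.380% of the starting material in the winter run and 0.540% in the midnight run, raced an uncatalysed step for the same starting material, so I counted its turnovers.

| flask | starting material | second substrate | free catalyst | remark | time |
|---|---|---|---|---|---|
| winter | 0.050 M | 0.050 M | 0.19 mM | run made earlier |  |
| midnight | 0.050 M | 0.050 M | 0.27 mM | run made earlier |  |
| larch | 0.050 M | 0.0500 M | 0.25 mM |  | 10 min |
| elm | 0.050 M | 0.0500 M | 0.33 mM |  | 10 min |

| run | time / min | catalyst intermediate A / % | target / % | uncatalysed product / % | starting material / % |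
|---|---|---|---|---|---|
| winter | 0.417 | 0.8 | 6.6 | 40.8 | 54.2 |
| winter | 1.33 | 0 | 13.9 | 72.4 | 14.0 |
| winter | 2.50 | 0 | 19.5 | 79.2 | 0.5 |
| winter | 4.00 | 1.4 | 18.1 | 80.9 | 0.5 |
| winter | 5.00 | 0.2 | 20.2 | 81.3 | 0 |
| midnight | 0.417 | 0 | 9.7 | 35.1 | 52.9 |
| midnight | 1.33 | 0 | 20.3 | 68.6 | 11.2 |
| midnight | 2.50 | 0.9 | 25.8 | 73.5 | 1.2 |
| midnight | 4.00 | 0 | 24.8 | 74.4 | 0 |
| midnight | 5.00 | 1.0 | 25.6 | 72.3 | 0 |

(standard deviation of a reading: 1 percentage point)

- which of these there is most of at the end, counted by the starting material in it, larch (catalyst intermediate A / starting material / target / uncatalysed product)
- which of these there is most of at the end, counted by the starting material in it, elm (catalyst intermediate A / starting material / target / uncatalysed product)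
- final amount of the leader among these, as a percentage of the starting material charged, in larch
- final amount of the leader among these, as a percentage of the starting material charged, in elm

- what was read earlier has a scatter of 1 percentage point, one standard deviation
- steps that have been proposed: second substrate + free catalyst <-> catalyst intermediate B; starting material -> uncatalysed product; catalyst intermediate B + target -> spent catalyst; catalyst intermediate A -> free catalyst + target; catalyst intermediate B -> free catalyst + second product; starting material + free catalyst <-> catalyst intermediate A

Starting material read 0% at 5.00 min in the winter run and 0% in the midnight run, while target and uncatalysed product summed to 101% and 97.9%. The final split between those two was therefore what I had to reckon, with x the catalyst as a fraction of the starting material.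

I solved two extreme flasks. In the first, each catalyst stays busy and turns the same number of times whatever x is, so target = N x. The winter run gave N = 53.2, which predicted 28.7% of target for the midnight run, but that run read 25.6%.

In the second, the catalyst is far from full, both routes are first order in starting material, and the split stays constant. The winter run gave 65.4 turnovers of target per catalyst for each whole charge lost to the uncatalysed route, the selectivity factor s. So, with starting material and second substrate held at the charges of these runs:

target / uncatalysed product = s x

uncatalysed product = 1 / (1 + s x)

This predicted 26.1% of target for the midnight run, whose own s was 65.6. The winter ratio did climb, from 0.162 at the first reading to 0.248 at the last, so the real flask leans somewhat towards the first extreme. Still, the midnight reading stood at the second, and I reckoned with that: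

larch: x = 0.500%, s x = 0.327, uncatalysed product = 75.4%

elm: x = 0.660%, s x = 0.432, uncatalysed product = 69.9%

The forecast, made by someone who saw these runs, gave uncatalysed product the lead at 75.7% in larch and 70.7% in elm, noting that the “mass balance closes on target plus uncatalysed product”. The flasks gave uncatalysed product the lead at 75.9% in larch and 70.0% in elm.

    second substrate + free catalyst ⇌ catalyst intermediate B (K = 120 L mol⁻¹, k = 150 L mol⁻¹ s⁻¹)
    starting material → uncatalysed product (k = 0.0200 s⁻¹)
    catalyst intermediate B + target → spent catalyst (k = 0.120 L mol⁻¹ s⁻¹)
    catalyst intermediate A → free catalyst + target (k = 1.90 s⁻¹)
    catalyst intermediate B → free catalyst + second product (k = 4.20 s⁻¹)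
    starting material + free catalyst ⇌ catalyst intermediate A (K = 37.0 L mol⁻¹, k = 4300 L mol⁻¹ s⁻¹)

Uncatalysed product ended at 70.0% in elm and 75.9% in larch, and that gap comes from the difference in their charge of free catalyst: with larch's charge, elm gives 75.9% instead of 70.0%. Elm's own final split returns an s of 65.0. In a neighbour of elm charged with 0.0013 M of free catalyst, x is 2.60% and s x is 1.70, which passes unity, so the count puts target ahead at 63.0%. That neighbour flask ended with target in the lead at 64.6%.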